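**Strategy.** The route rests on disconnecting ring A at the C3–C4 bond: C4, which carries two methyls and sits between the ring-fusion carbon C5 and the C3 carbinol, is formed as a tertiary radical from an isopropenyl group and captured by a C3 aldehyde. One iron-hydride operation therefore closes ring A, creates the gem-dimethyl group and sets the C3 hydroxyl on a carvone-derived ring B. The precursor is a cyclohexenone bearing the C10 methyl, a trans-disposed 3-oxopropyl chain and the C5 isopropenyl group. The resulting rings A/B unit is elaborated to a C11 iodide and joined to a rings D/E alkenyl iodide by B-alkyl Suzuki coupling.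

Key step: step 5

Numbering: ring A = C1–C5, C10; ring B = C5–C10; C11 on C9; C12=C13; ring D = C13–C18; ring E = C17–C22; methyls on C4 (two), C8, C10, C17, C19, C20; in rings A/B, β is the face of the C10 methyl, in rings D/E, β is the face of the C17 methyl; the target is then 3β-OH, 5α-H, 8β-Me, 9α-H, 10β-Me, 12E, 17β-Me, 18β-H, 19β-Me, 20β-Me, 20α-OH.

Assumption: the deracemising Michael addition of step 11 is expected to give C17 in high but not complete enantiomeric purity; since iodide 13 is enantiopure, any minor enantiomer of 28 should surface after step 19 as a separable diastereomer.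

Step 1
Reactants: 1 (R)-(−)-carvone; 2 iodomethane
Product: 3 (5R,6S)-2,6-dimethyl-5-(prop-1-en-2-yl)cyclohex-2-en-1-one (6-methylcarvone, trans isomer expected to predominate; the C6 epimer is carried along)
Conditions: LiN(iPr)2, THF, −78 °C; then 2, −78 to 0 °C
Reagents that add atoms: none
Why: Kinetic deprotonation at the alpha-prime CH2 by the hindered lithium amide and SN2 methylation of the cross-conjugated enolate (enolate alkylation) install the future C10 methyl, and the new centre needs no control because it is planarised again in step 2.

Step 2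
Reactants: 3 6-methylcarvone; 4 allyl bromide
Product: 5 (5S,6S)-6-allyl-2,6-dimethyl-5-(prop-1-en-2-yl)cyclohex-2-en-1-one (allyl trans to isopropenyl)
Conditions: LiN(iPr)2, THF, −78 °C; then 4, −78 °C to rt
Reagents that add atoms: none
Why: Enolate alkylation of the trisubstituted alpha-prime carbon with the reactive allylic bromide should occur on the face opposite the neighbouring isopropenyl group, so the chain ends up trans to isopropenyl and the methyl cis, which is the C5/C10 relationship of the trans-decalin.

Step 3
Reactants: 5 allyl ketone
Product: 6 (5S,6S)-6-(3-hydroxypropyl)-2,6-dimethyl-5-(prop-1-en-2-yl)cyclohex-2-en-1-one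
Conditions: disiamylborane (from BH3·SMe2 and 2-methylbut-2-ene), THF, 0 °C; then H2O2, pH 7 phosphate buffer, 0 °C to rt
Reagents that add atoms: hydrogen peroxide, OO
Why: Anti-Markovnikov Brown hydroboration with the bulky dialkylborane should select the monosubstituted allyl alkene over the 1,1-disubstituted isopropenyl group, the enone alkene and the hindered conjugated ketone, and neutral peroxide oxidation of the C–B bond avoids nucleophilic epoxidation of the enone.

Step 4
Reactants: 6 hydroxy ketone
Product: 7 3-[(1S,6S)-1,3-dimethyl-2-oxo-6-(prop-1-en-2-yl)cyclohex-3-en-1-yl]propanal (key-step precursor)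
Conditions: Dess–Martin periodinane, NaHCO3, CH2Cl2, rt
Reagents that add atoms: none
Why: Dess–Martin oxidation converts the primary alcohol into the aldehyde under buffered neutral conditions that leave the enone, the isopropenyl group and the quaternary centre untouched.

Step 5
Reactants: 7 keto aldehyde
Product: 8 (4aS,6S,8aS)-6-hydroxy-2,5,5,8a-tetramethyl-4a,5,6,7,8,8a-hexahydronaphthalen-1(4H)-one (3β-hydroxy-11-nordrim-7-en-9-one, trans-fused)
Conditions: Fe(acac)3 (0.5 equiv), PhSiH3 (2.5 equiv), EtOH/ethylene glycol 5:1 (0.02 M), 60 °C
Reagents that add atoms: none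
Why: An iron hydride generated from Fe(acac)3 and PhSiH3 transfers a hydrogen atom to the terminal CH2 of the electron-rich isopropenyl group (Mukaiyama-type metal-hydride hydrogen-atom transfer), which makes that carbon the second C4 methyl and leaves a tertiary radical at C4. The radical adds to the tethered aldehyde carbon in a 6-exo-trig closure that forms the C3–C4 bond and ring A, and the alkoxy radical is reduced by divalent iron and protonated by ethanol before it can fragment back, which returns trivalent iron. The closest known reaction types are the iron-mediated reductive radical cyclisation of alkene-tethered ketones and the intermolecular iron-hydride coupling of unactivated alkenes with aldehydes. The trans ring fusion follows from the pre-existing trans relation of the C10 chain and the C5 substituent, and the new C3 centre should be set by a chair transition state with the carbonyl oxygen pseudo-equatorial, free of 1,3-diaxial contacts with the axial hydrogens on C1 and C5, giving the 3β alcohol. The step needs hydrogen-atom transfer to the isopropenyl alkene in preference to the enone alkene and cyclisation in preference to intermolecular Giese addition, which the electron-poor, hindered character of the trisubstituted enone and the high dilution should secure.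

Step 6
Reactants: 8 hydroxy enone
Product: 9 3β-(tert-butyldimethylsilyloxy)-11-nordrim-7-en-9-one
Conditions: TBSCl, imidazole, DMF, 50 °C
Reagents that add atoms: tert-butyldimethylsilyl chloride, CC(C)(C)[Si](C)(C)Cl
Why: Silyl ether protection of the hindered secondary alcohol removes the only acidic proton before the ylide and organolithium steps and should survive borane, hydrogenation and iodination conditions.

Step 7
Reactants: 9 silyloxy enone
Product: 10 3β-(tert-butyldimethylsilyloxy)drima-7,9(11)-diene
Conditions: Ph3PCH3Br, KOtBu, toluene, 90 °C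
Reagents that add atoms: methyltriphenylphosphonium bromide, C[P+](c1ccccc1)(c1ccccc1)c1ccccc1.[Br-]
Why: Wittig methylenation with the small unstabilised ylide adds in a 1,2 sense to the hindered C9 ketone, which is flanked by the quaternary C10 and the sp2 carbon C8 so that no stereocentre can epimerise, and delivers C11 as an exocyclic methylene.

Step 8
Reactants: 10 diene
Product: 11 3β-(tert-butyldimethylsilyloxy)drim-7-en-11-ol (9α-H)
Conditions: 9-BBN, THF, rt to 50 °C; then NaOH, H2O2, 0 °C to rt
Reagents that add atoms: hydrogen peroxide, OO
Why: Brown hydroboration with 9-BBN should take place only at the terminal alkene of the diene, with boron at C11 and hydrogen delivered to C9 from the alpha face opposite the axial C10 methyl, which sets the 9α-hydrogen before oxidation with retention.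

Step 9
Reactants: 11 homoallylic alcohol
Product: 12 3β-(tert-butyldimethylsilyloxy)-8αH-driman-11-ol (8β-methyl, 9α-H)
Conditions: H2 (4 atm), PtO2, EtOAc, rt
Reagents that add atoms: none
Why: Heterogeneous catalytic hydrogenation should add hydrogen to the trisubstituted C7=C8 alkene from the alpha face, because the beta face is blocked by the axial C10 methyl and the C9 hydroxymethyl group, giving the 8α-hydrogen and the axial 8β-methyl.

Step 10
Reactants: 12 saturated alcohol
Product: 13 11-iodo-3β-(tert-butyldimethylsilyloxy)-8αH-drimane
Conditions: I2, PPh3, imidazole, toluene, 60 °C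
Reagents that add atoms: iodine, II
Why: Appel-type iodination (Garegg–Samuelsson conditions) converts the primary alcohol through its alkoxyphosphonium salt into the iodide by SN2 displacement without touching the stereocentres or the silyl ether.

Step 11
Reactants: 14 2-methylcyclohexanone (racemic); 15 (R)-1-phenylethylamine; 16 ethyl vinyl ketone
Product: 19 (S)-2-methyl-2-(3-oxopentyl)cyclohexan-1-one, via ketimine 17 (not isolated), via Michael-adduct ketimine 18 (not isolated)
Conditions: 14, 15, p-TsOH (cat.), toluene, reflux (Dean–Stark); then 16, THF, 40 °C; then 20% aq AcOH, rt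
Reagents that add atoms: water, O
Why: The chiral ketimine reacts through its more substituted secondary enamine tautomer in a deracemising Michael addition (d'Angelo reaction) in which the enone approaches the face away from the phenyl group, so the (R)-amine should set the (S)-quaternary centre that becomes C17 before mild acid hydrolysis releases the diketone and the auxiliary.

Step 12
Reactants: 19 diketone
Product: 20 (4aS)-1,4a-dimethyl-4,4a,5,6,7,8-hexahydronaphthalen-2(3H)-one
Conditions: NaOMe, MeOH, 60 °C
Reagents that add atoms: none
Why: Base-mediated intramolecular aldol condensation (the ring-closing half of a Robinson annulation) of the 1,5-diketone forms the six-membered enone with the C19 methyl on the alkene and leaves the quaternary centre untouched.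

Step 13
Reactants: 20 octalone
Product: 22 (4aS)-1,2,4a-trimethyl-3,4,4a,5,6,7-hexahydronaphthalene, via tertiary allylic alcohol 21 (not isolated)
Conditions: MeLi, Et2O, −78 to 0 °C; then p-TsOH (cat.), toluene, 60 °C
Reagents that add atoms: methyllithium, [Li]C
Why: 1,2-Addition of methyllithium to the enone carbonyl followed by acid-catalysed dehydration of the tertiary allylic alcohol through its allyl cation should give the thermodynamically preferred heteroannular diene (C19=C20 and C13=C18), so the configuration of the transient carbinol is irrelevant.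

Step 14
Reactants: 22 diene
Product: 23 (13α,20α)-dihydroxy rings D/E unit, 4a,7,8-trimethyldecahydronaphthalene-1,7-diol (trans-fused, 18α-H, 17β-Me, 19β-Me, 20β-Me)
Conditions: BH3·THF (4 equiv), THF, 0 °C to rt; then NaOH, H2O2, 50 °C
Reagents that add atoms: hydrogen peroxide, OO
Why: Brown hydroboration with excess borane should add first to the trisubstituted C13=C18 alkene with boron at C13 and then to the tetrasubstituted C19=C20 alkene with boron at the less hindered C20, both times syn and from the face opposite the angular C17 methyl, so that oxidation with retention gives the 20α-hydroxyl, the 19α-hydrogen (19β-methyl) and, for the time being, the 18α-hydrogen in one operation.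

Step 15
Reactants: 23 diol
Product: 25 cis-fused 20α-hydroxy-13-ketone (7-hydroxy-4a,7,8-trimethyloctahydronaphthalen-1(2H)-one; 18β-H), via trans-fused ketone 24 (not isolated)
Conditions: Dess–Martin periodinane, NaHCO3, CH2Cl2, rt; then K2CO3, MeOH, rt
Reagents that add atoms: none
Why: Dess–Martin oxidation of the secondary alcohol beside the inert tertiary one gives the trans-fused ketone, whose 1,3-diaxial clash between the C17 and C19 methyls should be relieved by base-mediated enolate epimerisation at C18 (thermodynamic control) to the cis-fused ketone in which the C19 methyl is equatorial.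

Step 16
Reactants: 25 hydroxy ketone
Product: 26 20α-(triethylsilyloxy) cis-fused 13-ketone
Conditions: TESOTf, 2,6-lutidine, CH2Cl2, −78 to 0 °C
Reagents that add atoms: triethylsilyl triflate, CC[Si](CC)(CC)OS(=O)(=O)C(F)(F)F
Why: Silyl ether protection of the tertiary alcohol with the reactive silyl triflate and a hindered pyridine base removes the acidic proton before the carbanion olefination and gives a group that is cleaved together with the TBS ether at the end.

Step 17
Reactants: 26 silyloxy ketone
Product: 27 (E)-alkenyl pinacol boronate (C13=C12H–Bpin, boron trans to C18)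
Conditions: CH2(Bpin)2, lithium 2,2,6,6-tetramethylpiperidide, THF, 0 °C; then 26, 0 °C to rt
Reagents that add atoms: bis(pinacolato)borylmethane, CC1(C)OB(CB2OC(C)(C)C(C)(C)O2)OC1(C)C
Why: Boron–Wittig olefination adds the lithiated geminal bis(boronate) to the ketone and eliminates a boron–oxygen pair in a syn fashion, and the remaining boryl group should prefer the side of the C14 methylene away from the branched ring-fusion carbon C18, giving the E-alkenylboronate, while any enolisation only returns the thermodynamically favoured cis ketone.

Step 18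
Reactants: 27 alkenyl boronate
Product: 28 (E)-alkenyl iodide (C13=C12H–I, iodine trans to C18)
Conditions: NaOH (aq), THF, 0 °C; then I2, 0 °C to rt
Reagents that add atoms: iodine, II
Why: Iododeboronation of the hydroxide-derived boronate ate complex should proceed with retention of alkene geometry and gives the E-alkenyl iodide needed as the sp2 coupling partner.

Step 19
Reactants: 13 alkyl iodide; 28 alkenyl iodide
Product: 31 bis-silyl ether of the target (3-O-TBS 20-O-TES), via alkyllithium 29 (not isolated), via borinate complex 30 (not isolated)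
Conditions: 13, B-methoxy-9-BBN, t-BuLi (2.1 equiv), Et2O, −78 °C, then THF, rt; then 28, Pd(dppf)Cl2 (5 mol%), K3PO4 (aq), DMF, rt
Reagents that add atoms: none
Why: Lithium–iodine exchange and trapping with B-methoxy-9-BBN give a borinate ate complex that should undergo B-alkyl Suzuki–Miyaura coupling with the alkenyl iodide with retention of alkene geometry, forming the C11–C12 bond without touching any stereocentre.

Step 20
Reactants: 31 bis-silyl ether
Product: 32 CNP0338143.1 (target)
Conditions: Bu4NF, THF, 60 °C
Reagents that add atoms: none
Why: Fluoride-mediated desilylation cleaves both silyl ethers under non-acidic conditions, which should free the secondary and tertiary alcohols without isomerising the trisubstituted exocyclic alkene or dehydrating the tertiary carbinol.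

**Compound list**

1 | (R)-(−)-carvone | CC1=CC[C@H](CC1=O)C(C)=C | starting material
2 | iodomethane | CI | starting material
3 | (5R,6S)-2,6-dimethyl-5-(prop-1-en-2-yl)cyclohex-2-en-1-one (trans isomer shown) | C[C@@H]1C(=O)C(C)=CC[C@H]1C(C)=C | intermediate
4 | allyl bromide | C=CCBr | starting material
5 | (5S,6S)-6-allyl-2,6-dimethyl-5-(prop-1-en-2-yl)cyclohex-2-en-1-one | C=CC[C@]1(C)C(=O)C(C)=CC[C@H]1C(C)=C | intermediate
6 | (5S,6S)-6-(3-hydroxypropyl)-2,6-dimethyl-5-(prop-1-en-2-yl)cyclohex-2-en-1-one | OCCC[C@]1(C)C(=O)C(C)=CC[C@H]1C(C)=C | intermediate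
7 | 3-[(1S,6S)-1,3-dimethyl-2-oxo-6-(prop-1-en-2-yl)cyclohex-3-en-1-yl]propanal | O=CCC[C@]1(C)C(=O)C(C)=CC[C@H]1C(C)=C | intermediate
8 | (4aS,6S,8aS)-6-hydroxy-2,5,5,8a-tetramethyl-4a,5,6,7,8,8a-hexahydronaphthalen-1(4H)-one | O=C1C(C)=CC[C@H]2C(C)(C)[C@@H](O)CC[C@]12C | intermediate
9 | 3β-(tert-butyldimethylsilyloxy)-11-nordrim-7-en-9-one | O=C1C(C)=CC[C@H]2C(C)(C)[C@@H](O[Si](C)(C)C(C)(C)C)CC[C@]12C | intermediate
10 | 3β-(tert-butyldimethylsilyloxy)drima-7,9(11)-diene | C=C1C(C)=CC[C@H]2C(C)(C)[C@@H](O[Si](C)(C)C(C)(C)C)CC[C@]12C | intermediate
11 | 3β-(tert-butyldimethylsilyloxy)drim-7-en-11-ol (9α-H) | OC[C@H]1C(C)=CC[C@H]2C(C)(C)[C@@H](O[Si](C)(C)C(C)(C)C)CC[C@]12C | intermediate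
12 | 3β-(tert-butyldimethylsilyloxy)-8αH-driman-11-ol (8β-Me, 9α-H) | OC[C@H]1[C@@H](C)CC[C@H]2C(C)(C)[C@@H](O[Si](C)(C)C(C)(C)C)CC[C@]12C | intermediate
13 | 11-iodo-3β-(tert-butyldimethylsilyloxy)-8αH-drimane | IC[C@H]1[C@@H](C)CC[C@H]2C(C)(C)[C@@H](O[Si](C)(C)C(C)(C)C)CC[C@]12C | intermediate
14 | 2-methylcyclohexanone (racemic) | CC1CCCCC1=O | starting material
15 | (R)-1-phenylethylamine | C[C@@H](N)c1ccccc1 | starting material
16 | ethyl vinyl ketone (pent-1-en-3-one) | CCC(=O)C=C | starting material
17 | N-[(R)-1-phenylethyl] ketimine of 2-methylcyclohexanone | C[C@@H](N=C1CCCCC1C)c1ccccc1 | intermediate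
18 | N-[(R)-1-phenylethyl] ketimine of (S)-2-methyl-2-(3-oxopentyl)cyclohexanone | C[C@@H](N=C1CCCC[C@@]1(C)CCC(=O)CC)c1ccccc1 | intermediate
19 | (S)-2-methyl-2-(3-oxopentyl)cyclohexan-1-one | O=C1CCCC[C@@]1(C)CCC(=O)CC | intermediate
20 | (4aS)-1,4a-dimethyl-4,4a,5,6,7,8-hexahydronaphthalen-2(3H)-one | CC1=C2CCCC[C@@]2(C)CCC1=O | intermediate
21 | (4aS)-1,2,4a-trimethyl-2,3,4,4a,5,6,7,8-octahydronaphthalen-2-ol (both C2 epimers) | CC1=C2CCCC[C@@]2(C)CCC1(C)O | intermediate
22 | (4aS)-1,2,4a-trimethyl-3,4,4a,5,6,7-hexahydronaphthalene | CC1=C(C)CC[C@]2(C)CCCC=C12 | intermediate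
23 | trans-fused 13α,20α-diol (4a,7,8-trimethyldecahydronaphthalene-1,7-diol; 18α-H, 17β/19β/20β-Me) | C[C@@H]1[C@@H]2[C@@H](O)CCC[C@@]2(C)CC[C@@]1(C)O | intermediate
24 | trans-fused 20α-hydroxy-13-ketone (18α-H) | C[C@@H]1[C@@H]2C(=O)CCC[C@@]2(C)CC[C@@]1(C)O | intermediate
25 | cis-fused 20α-hydroxy-13-ketone (18β-H; 7-hydroxy-4a,7,8-trimethyloctahydronaphthalen-1(2H)-one) | C[C@@H]1[C@H]2C(=O)CCC[C@@]2(C)CC[C@@]1(C)O | intermediate
26 | 20α-triethylsilyl ether of 25 | C[C@@H]1[C@H]2C(=O)CCC[C@@]2(C)CC[C@@]1(C)O[Si](CC)(CC)CC | intermediate
27 | (E)-alkenyl pinacol boronate of 26 (C13=C12H–Bpin) | C[C@@H]1[C@H]2/C(=C/B3OC(C)(C)C(C)(C)O3)CCC[C@@]2(C)CC[C@@]1(C)O[Si](CC)(CC)CC | intermediate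
28 | (E)-alkenyl iodide (C13=C12H–I) | C[C@@H]1[C@H]2/C(=C/I)CCC[C@@]2(C)CC[C@@]1(C)O[Si](CC)(CC)CC | intermediate
29 | C11 alkyllithium from 13 | [Li]C[C@H]1[C@@H](C)CC[C@H]2C(C)(C)[C@@H](O[Si](C)(C)C(C)(C)C)CC[C@]12C | intermediate
30 | lithium B-alkyl-B-methoxy-9-borabicyclo[3.3.1]nonane ate complex of 29 | [Li+].CO[B-]1(C[C@H]2[C@@H](C)CC[C@H]3C(C)(C)[C@@H](O[Si](C)(C)C(C)(C)C)CC[C@]23C)C2CCCC1CCC2 | intermediate
31 | 3-O-TBS, 20-O-TES ether of the target | C[C@@H]1[C@H]2/C(=C/C[C@H]3[C@@H](C)CC[C@H]4C(C)(C)[C@@H](O[Si](C)(C)C(C)(C)C)CC[C@]34C)CCC[C@@]2(C)CC[C@@]1(C)O[Si](CC)(CC)CC | intermediate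
32 | CNP0338143.1 | C[C@@H]1[C@H]2/C(=C/C[C@H]3[C@@H](C)CC[C@H]4C(C)(C)[C@@H](O)CC[C@]34C)CCC[C@@]2(C)CC[C@@]1(C)O | target

**Step count and risks**

Total step count: 20. Longest linear sequence: 12 steps (steps 1–10, 19, 20); the rings D/E branch (steps 11–18) is 8 steps before the union.

Most likely to fail:

Step 5. The radical addition to the aldehyde may show poor facial control at C3 (axial versus equatorial carbinol), and premature reduction of the C4 radical would compete with ring closure. Fallback: the cyclisation is run from 7 as before, and the crude mixture of 8 and its C3 epimer, the 3α-alcohol F1, is oxidised with Dess–Martin periodinane to the 3,9-dione F2. The saturated C3 ketone is then reduced with NaBH4 (MeOH, −20 °C) in preference to the hindered conjugated C9 ketone; axial hydride attack on a 4,4-dimethyl-3-ketone should give the equatorial 3β-alcohol. The route is rejoined at 8, with the C3 configuration now set by hydride reduction instead of by the radical step.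

Step 14. Boron may be delivered to C19 instead of C20 on the tetrasubstituted alkene, or the second hydroboration may stall at the hindered alkene. Fallback, setting out from 22:
- 9-BBN then NaOH/H2O2 hydroborates only the trisubstituted C13=C18 alkene and gives the homoallylic alcohol F3.
- mCPBA epoxidises the tetrasubstituted alkene anti to the C17 methyl to give the epoxy alcohol F4.
- Dess–Martin oxidation gives the β,γ-epoxy ketone F5.
- Et3N opens the epoxide by E1cB elimination to the γ-hydroxy enone F6, with the C20–O bond (and hence the 20α-hydroxyl) retained.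
- Hydroxyl-directed hydrogenation with [Ir(cod)(PCy3)(py)]PF6 and H2 adds both hydrogens on the hydroxyl face, opposite the C17 methyl, and gives 24, which is epimerised to 25 as in step 15.

Step 19. Transmetalation of the β-branched, hindered alkyl group from boron to palladium may be slow, so that protodeboronation and reduction of the alkenyl iodide take over. Fallback: 13 and 28 are joined directly by nickel-catalysed reductive cross-electrophile coupling (NiBr2(dme), 4,4'-di-tert-butyl-2,2'-bipyridine, Mn powder, NaI, DMA, rt). The C11 radical from 13 is captured by the alkenylnickel species from 28 with retention of alkene geometry, so no organoboron intermediate is needed. The route is rejoined at 31; this fallback makes no new compound, F0.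

**Further compounds**

F1 | step 5 | (4aS,6R,8aS)-6-hydroxy-2,5,5,8a-tetramethyl-4a,5,6,7,8,8a-hexahydronaphthalen-1(4H)-one (3α-epimer of 8) | O=C1C(C)=CC[C@H]2C(C)(C)[C@H](O)CC[C@]12C
F2 | step 5 | 11-nordrim-7-ene-3,9-dione | O=C1C(C)=CC[C@H]2C(C)(C)C(=O)CC[C@]12C
F3 | step 14 | trans-fused 13α-hydroxy-19(20)-ene (4a,7,8-trimethyl-1,2,3,4,4a,5,6,8a-octahydronaphthalen-1-ol, 18α-H) | CC1=C(C)CC[C@]2(C)CCC[C@H](O)[C@@H]12
F4 | step 14 | 19α,20α-epoxide of F3 | C[C@@]12O[C@]1(C)CC[C@]3(C)CCC[C@H](O)[C@@H]23
F5 | step 14 | 19α,20α-epoxy-13-ketone | C[C@@]12O[C@]1(C)CC[C@]3(C)CCCC(=O)[C@@H]23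
F6 | step 14 | 20α-hydroxy-18(19)-en-13-one (7-hydroxy-4a,7,8-trimethyl-3,4,4a,5,6,7-hexahydronaphthalen-1(2H)-one) | CC1=C2C(=O)CCC[C@@]2(C)CC[C@@]1(C)O
F0 | step 19 | none | none
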